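Ring B is cut at C-3'–C-4' and C-5'–C-6', a [4+2] disconnection. It travels through the asymmetric step as a 4-methoxy-3-thienyl group. S-oxidation then unmasks a locked s-cis, electron-poor diene (C-6', C-1', C-2', C-3'). In one operation this thiophene 1,1-dioxide adds 1,1,2-trimethoxyethene (C-4', C-5'), expels SO2 and loses methanol, giving the complete 2,4,5-trimethoxyphenyl ring. The step exploits the 1,2,4-oxygen pattern of ring B and its two CH positions, C-3' and C-6'. These are the thiophene α-carbons, and both ethene carbons end as C–OMe, so orientation is immaterial. C-2 is set earlier by rhodium-catalysed conjugate addition, and (NH4)2Ce(NO3)6 finally releases the quinone.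

Key step: step 8

Remark: ring B is numbered C-1' (bonded to C-2) to C-6', with oxygen on C-2', C-4' and C-5'; the sense of induction in step 5 is assumed by analogy with 2-cyclohexenone, and the (1R,4R)-ligand would be used if it proved opposite.

Step 1
Reactants: 1 1-(2,6-dihydroxy-4-methoxyphenyl)ethan-1-one
Product: 2 1-(2,6-dihydroxy-4-methoxy-3,5-dimethylphenyl)ethan-1-one
Conditions: MeI (2.2 equiv), KOH (4 equiv), MeOH/H2O, 0 → 40 °C
Reagents that add atoms: iodomethane CI
Why: Nuclear C-methylation of a phloroglucinol-type phenolate (C-alkylation of an ambident phenoxide in a protic solvent) should place one methyl group on each of the two equivalent free ring carbons, which are ortho and para to the phenoxide oxygens, while hydrogen bonding of the solvent to oxygen disfavours O-alkylation.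

Step 2
Reactants: 2 1-(2,6-dihydroxy-4-methoxy-3,5-dimethylphenyl)ethan-1-one
Product: 4 5-hydroxy-7-methoxy-6,8-dimethyl-4H-chromen-4-one, via enaminone 3 (not isolated)
Conditions: Me2NCH(OMe)2 (1.5 equiv), toluene, 90 °C; then aq HCl (2 M), CH2Cl2, 40 °C
Reagents that add atoms: N,N-dimethylformamide dimethyl acetal COC(OC)N(C)C
Why: Condensation of the acetyl CH3 with the amide acetal gives the enaminone, and acid then triggers conjugate addition of one of the two equivalent ortho OH groups with loss of dimethylamine (enaminone route to chromones), leaving the other OH as the chelated 5-OH.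

Step 3
Reactants: 5 3,4-dibromothiophene
Product: 6 3-bromo-4-methoxythiophene
Conditions: NaOMe (1.1 equiv), CuI (10 mol %), MeOH/NMP, 110 °C
Reagents that add atoms: sodium methoxide C[O-].[Na+]
Why: Ullmann-type copper-catalysed methoxylation of a bromothiophene, in which the limited amount of methoxide and the lower reactivity of the electron-richer monoether towards a second exchange should hold the reaction at 6.

Step 4
Reactants: 6 3-bromo-4-methoxythiophene
Product: 9 (4-methoxythiophen-3-yl)boronic acid, via thienyllithium 7 (not isolated), via lithium borate 8 (not isolated)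
Conditions: B(OiPr)3 (1.3 equiv), then n-BuLi (1.05 equiv), Et2O, −78 °C; aq HCl (1 M), 0 °C
Reagents that add atoms: triisopropyl borate CC(C)OB(OC(C)C)OC(C)C; water O
Why: Bromine–lithium exchange is faster than ring deprotonation at −78 °C, the borate present in the flask traps the 3-thienyllithium before it can isomerise to the 2-lithio species, and acid hydrolysis of the ate complex gives the boronic acid (lithiation–borylation).

Step 5
Reactants: 4 5-hydroxy-7-methoxy-6,8-dimethyl-4H-chromen-4-one; 9 (4-methoxythiophen-3-yl)boronic acid
Product: 10 (S)-5-hydroxy-7-methoxy-2-(4-methoxythiophen-3-yl)-6,8-dimethylchroman-4-one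
Conditions: 9 (2 equiv), [RhCl(C2H4)2]2 (2.5 mol %), (1S,4S)-2,5-diphenylbicyclo[2.2.2]octa-2,5-diene (5.5 mol %), KOH (10 mol %), dioxane/H2O 10:1, 40 °C
Reagents that add atoms: none
Why: Rhodium-catalysed asymmetric 1,4-addition of a boronic acid (Hayashi–Miyaura reaction) to a chromone, in which the thienyl group is transferred from monovalent rhodium to C-2 on the enone face left open by the C2-symmetric chiral diene, which sets C-2 as S, and water protonates the rhodium enolate.

Step 6
Reactants: 10 (S)-5-hydroxy-7-methoxy-2-(4-methoxythiophen-3-yl)-6,8-dimethylchroman-4-one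
Product: 12 (S)-5-hydroxy-7-methoxy-2-(4-methoxy-1,1-dioxidothiophen-3-yl)-6,8-dimethylchroman-4-one, via thiophene 1-oxide 11 (not isolated)
Conditions: dimethyldioxirane (3 equiv, about 0.07 M in acetone), CH2Cl2, −20 → 0 °C; evaporate below 0 °C, use at once
Reagents that add atoms: dimethyldioxirane CC1(C)OO1
Why: Two successive electrophilic oxygen transfers from the dioxirane to sulfur (thiophene to thiophene 1,1-dioxide oxidation), the second being faster because 11 is no longer aromatic, run cold and neutral with acetone as the only by-product, so that the chelated acylphenol, the ketone, the aryl ethers and C-2 should survive and the labile diene is obtained by evaporation alone.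

Step 7
Reactants: 13 1,1,2,2-tetramethoxyethane
Product: 14 1,1,2-trimethoxyethene
Conditions: TMSOTf (1.1 equiv), iPr2NEt (1.3 equiv), CH2Cl2, −20 → 23 °C; pentane, cold aq NaOH wash; distil from K2CO3
Reagents that add atoms: none
Why: The silyl triflate ionises one acetal to an oxocarbenium ion and the hindered amine removes the neighbouring acetal proton (acetal to enol ether elimination), which here can only give the ketene acetal 14.

Step 8
Reactants: 12 (S)-5-hydroxy-7-methoxy-2-(4-methoxy-1,1-dioxidothiophen-3-yl)-6,8-dimethylchroman-4-one; 14 1,1,2-trimethoxyethene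
Product: 17 (S)-5-hydroxy-7-methoxy-6,8-dimethyl-2-(2,4,5-trimethoxyphenyl)chroman-4-one, via bicyclic sulfone 15 (not isolated), via cyclohexadiene 16 (not isolated)
Conditions: 14 (6 equiv), toluene, 4 Å MS, 70 °C, sealed tube; evaporate; PPTS (5 mol %), CH2Cl2, 23 °C
Reagents that add atoms: none
Why: The cyclic dienyl sulfone 12 is locked s-cis, non-aromatic and LUMO-lowered by the SO2 group, so it should undergo an inverse-electron-demand Diels–Alder reaction with the very electron-rich ketene acetal 14 through its two α-carbons (C-3' and C-6'), forming C-3'–C-4' and C-6'–C-5' in one concerted, asynchronous suprafacial event to give 15. Cheletropic loss of SO2 from this 7-thiabicyclo[2.2.1]heptene 7,7-dioxide gives cyclohexadiene 16, and 1,2-elimination of methanol from its ketal carbon (completed by a trace of PPTS) aromatises it to 17. The closest known reaction type is the thiophene 1,1-dioxide Diels–Alder/SO2-extrusion benzannulation, combined with the ketene-acetal aromatisation known from electron-poor 2-pyranones. Ring B is closed by intermolecular [4π+2π] cycloaddition, not by a stepwise exo or endo cyclisation, and the sulfone bridge is only a temporary second ring. The sp3 centres created at C-3', C-4', C-5' and C-6' are all erased on aromatisation, so no new stereocentre has to be controlled, and C-2 is a spectator under these neutral conditions. The step needs cross-cycloaddition to beat self-dimerisation of 12 and protonation of 14 by the 5-OH, which the 3,4-disubstitution of the diene, the intramolecular hydrogen bond of that OH and the excess of 14 should secure, while regiochemistry needs no control because both orientations converge on 17.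

Step 9
Reactants: 17 (S)-5-hydroxy-7-methoxy-6,8-dimethyl-2-(2,4,5-trimethoxyphenyl)chroman-4-one
Product: 18 (S)-2-(5-hydroxy-7-methoxy-6,8-dimethyl-4-oxochroman-2-yl)-5-methoxycyclohexa-2,5-diene-1,4-dione
Conditions: (NH4)2Ce(NO3)6 (2.5 equiv), MeCN/H2O 3:1, 0 °C
Reagents that add atoms: water O
Why: Oxidative demethylation of a 1,4-dimethoxyarene by tetravalent cerium, in which ring B, the most electron-rich arene, is oxidised to its radical cation, water adds at C-2' and C-5' (the only para-related OMe pair) and two molecules of methanol leave, so that the 4'-OMe stays as the vinylogous ester while the acyl-deactivated ring A and the C-2 stereocentre should survive the short, cold, weakly acidic treatment.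

Compound list
1 | 1-(2,6-dihydroxy-4-methoxyphenyl)ethan-1-one | CC(=O)c1c(O)cc(OC)cc1O | starting material
2 | 1-(2,6-dihydroxy-4-methoxy-3,5-dimethylphenyl)ethan-1-one | CC(=O)c1c(O)c(C)c(OC)c(C)c1O | intermediate
3 | (E)-3-(dimethylamino)-1-(2,6-dihydroxy-4-methoxy-3,5-dimethylphenyl)prop-2-en-1-one | CN(C)/C=C/C(=O)c1c(O)c(C)c(OC)c(C)c1O | intermediate
4 | 5-hydroxy-7-methoxy-6,8-dimethyl-4H-chromen-4-one | O=C1C=COc2c(C)c(OC)c(C)c(O)c12 | intermediate
5 | 3,4-dibromothiophene | Brc1cscc1Br | starting material
6 | 3-bromo-4-methoxythiophene | COc1cscc1Br | intermediate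
7 | (4-methoxythiophen-3-yl)lithium | [Li]c1cscc1OC | intermediate
8 | lithium triisopropoxy(4-methoxythiophen-3-yl)borate | [Li+].COc1cscc1[B-](OC(C)C)(OC(C)C)OC(C)C | intermediate
9 | (4-methoxythiophen-3-yl)boronic acid | COc1cscc1B(O)O | intermediate
10 | (S)-5-hydroxy-7-methoxy-2-(4-methoxythiophen-3-yl)-6,8-dimethylchroman-4-one | COc1cscc1[C@@H]1CC(=O)c2c(O)c(C)c(OC)c(C)c2O1 | intermediate
11 | (S)-5-hydroxy-7-methoxy-2-(4-methoxy-1-oxidothiophen-3-yl)-6,8-dimethylchroman-4-one (mixture at sulfur) | COC1=CS(=O)C=C1[C@@H]1CC(=O)c2c(O)c(C)c(OC)c(C)c2O1 | intermediate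
12 | (S)-5-hydroxy-7-methoxy-2-(4-methoxy-1,1-dioxidothiophen-3-yl)-6,8-dimethylchroman-4-one | COC1=CS(=O)(=O)C=C1[C@@H]1CC(=O)c2c(O)c(C)c(OC)c(C)c2O1 | intermediate
13 | 1,1,2,2-tetramethoxyethane (glyoxal bis(dimethyl acetal)) | COC(OC)C(OC)OC | starting material
14 | 1,1,2-trimethoxyethene | COC=C(OC)OC | intermediate
15 | (2S)-5-hydroxy-7-methoxy-6,8-dimethyl-2-(2,5,6,6-tetramethoxy-7,7-dioxido-7-thiabicyclo[2.2.1]hept-2-en-3-yl)chroman-4-one (diastereomer mixture, polarity-matched orientation drawn) | COC1=C([C@@H]3CC(=O)c4c(O)c(C)c(OC)c(C)c4O3)C2C(OC)C(OC)(OC)C1S2(=O)=O | intermediate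
16 | (2S)-5-hydroxy-7-methoxy-6,8-dimethyl-2-(3,4,4,6-tetramethoxycyclohexa-1,5-dien-1-yl)chroman-4-one (epimer mixture at the ring CH(OMe)) | COC1=CC(OC)(OC)C(OC)C=C1[C@@H]1CC(=O)c2c(O)c(C)c(OC)c(C)c2O1 | intermediate
17 | (S)-5-hydroxy-7-methoxy-6,8-dimethyl-2-(2,4,5-trimethoxyphenyl)chroman-4-one | COc1cc(OC)c(cc1OC)[C@@H]1CC(=O)c2c(O)c(C)c(OC)c(C)c2O1 | intermediate
18 | (S)-2-(5-hydroxy-7-methoxy-6,8-dimethyl-4-oxochroman-2-yl)-5-methoxycyclohexa-2,5-diene-1,4-dione | COC1=CC(=O)C([C@@H]2CC(=O)c3c(O)c(C)c(OC)c(C)c3O2)=CC1=O | target

Total step count: 9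
Longest linear sequence: 6 steps (5 → 6 → 9 → 10 → 12 → 17 → 18). The branch 1 → 2 → 4 → 10 → 12 → 17 → 18 is equally long.

Steps most likely to fail

Step 8. The diene may dimerise, or the ketene acetal may be used up by proton transfer from the 5-OH, before the cross-cycloaddition takes place. Fallback: the same ring construction is moved to the small-molecule stage, where the diene is more electron-poor and carries neither OH nor stereocentre. It sets out from 6, which is oxidised with dimethyldioxirane to 3-bromo-4-methoxythiophene 1,1-dioxide F1. Heating with 14 should give, after loss of SO2 and methanol, 1-bromo-2,4,5-trimethoxybenzene F2. Bromine–lithium exchange and borylation as in step 4 give (2,4,5-trimethoxyphenyl)boronic acid F3. The rhodium-catalysed addition of step 5, now with F3 and 4, comes back to the route at 17.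

Step 6. The oxidant may attack the enol ether C=C bond of the methoxythiophene or ring A instead of sulfur. Fallback: the sulfone is made before any donor group is present. It sets out from 5, which is oxidised with CF3CO3H (from H2O2 and (CF3CO)2O) to 3,4-dibromothiophene 1,1-dioxide F4. Addition–elimination of one equivalent of NaOMe at the β-bromovinyl sulfone gives 3-bromo-4-methoxythiophene 1,1-dioxide F1. This is carried on through 1-bromo-2,4,5-trimethoxybenzene F2 and (2,4,5-trimethoxyphenyl)boronic acid F3 as described above and comes back to the route at 17.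

Step 5. Binding of the thiophene sulfur or of the phenoxide to rhodium, protodeboronation of the electron-rich boronic acid, or poor facial selectivity may spoil the addition. Fallback: classical flavanone assembly followed by resolution. It sets out from 6 and 2. Compound 6 is lithiated as in step 4 and quenched with DMF to give 4-methoxythiophene-3-carbaldehyde F5. Claisen–Schmidt condensation with 2 (KOH, EtOH) gives (E)-1-(2,6-dihydroxy-4-methoxy-3,5-dimethylphenyl)-3-(4-methoxythiophen-3-yl)prop-2-en-1-one F6. Oxa-Michael cyclisation (NaOAc, EtOH, reflux) gives rac-5-hydroxy-7-methoxy-2-(4-methoxythiophen-3-yl)-6,8-dimethylchroman-4-one F7. Preparative chromatography on a chiral stationary phase gives 10, where the route is rejoined. The unwanted (R)-5-hydroxy-7-methoxy-2-(4-methoxythiophen-3-yl)-6,8-dimethylchroman-4-one F8 is racemised with NaOAc and recycled.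

Further compounds
F1 | step 8 | 3-bromo-4-methoxythiophene 1,1-dioxide | COC1=CS(=O)(=O)C=C1Br
F2 | step 8 | 1-bromo-2,4,5-trimethoxybenzene | COc1cc(OC)c(Br)cc1OC
F3 | step 8 | (2,4,5-trimethoxyphenyl)boronic acid | COc1cc(OC)c(cc1OC)B(O)O
F4 | step 6 | 3,4-dibromothiophene 1,1-dioxide | BrC1=CS(=O)(=O)C=C1Br
F5 | step 5 | 4-methoxythiophene-3-carbaldehyde | COc1cscc1C=O
F6 | step 5 | (E)-1-(2,6-dihydroxy-4-methoxy-3,5-dimethylphenyl)-3-(4-methoxythiophen-3-yl)prop-2-en-1-one | COc1cscc1/C=C/C(=O)c1c(O)c(C)c(OC)c(C)c1O
F7 | step 5 | rac-5-hydroxy-7-methoxy-2-(4-methoxythiophen-3-yl)-6,8-dimethylchroman-4-one | COc1cscc1C1CC(=O)c2c(O)c(C)c(OC)c(C)c2O1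
F8 | step 5 | (R)-5-hydroxy-7-methoxy-2-(4-methoxythiophen-3-yl)-6,8-dimethylchroman-4-one | COc1cscc1[C@H]1CC(=O)c2c(O)c(C)c(OC)c(C)c2O1
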